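**Strategy.** Ring A (C1–C5, C10) with its vicinal C4/C5 methyl pair next to the oxygenated C3 is disconnected back to a cyclopentanone: C4, carrying its methyl, is inserted between the C3 carbonyl and the quaternary C5 of a cis-hydrindanone derived from the (S)-Hajos–Parrish ketone. The key step, a selenium-triggered semipinacol 1,2-shift of the quaternary carbon, turns the five-membered ring into the six-membered ring, creates the C4–C5 bond and, after equilibration, the C4 stereocentre. Its precursor is a 1-[1-(phenylselanyl)ethyl]cyclopentanol. The purchased C5 centre then relays C10, C4, C3, C9 and C7 through the cis-decalin conformation; both senecioates are installed together.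

Key step: step 5

Remark: eremophilane numbering is used throughout (ring A = C1–C5/C10, ring B = C5–C10); β is the face of the C4 and C5 methyl groups, so the target is 3α,4β,5β,7β,9β,10β-H (3R,4R,5R,7R,9R,10S).

**Step 1**
Reactants: 1 acetaldehyde; 2 benzeneselenol
Product: 3 1,1-bis(phenylselanyl)ethane
Conditions: ZnCl2 (0.5 equiv), CH2Cl2, 0 °C → rt
Reagents that add atoms: acetaldehyde, CC=O; benzeneselenol, [SeH]c1ccccc1
Why: Lewis-acid-catalysed selenoacetalisation of an aldehyde with a selenol is the standard entry to selenoacetals.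

**Step 2**
Reactants: 4 (S)-Hajos–Parrish ketone
Product: 5 (3aR,7aS)-7a-methylhexahydro-1H-indene-1,5(4H)-dione (cis-fused)
Conditions: H2 (1 atm), 10% Pd/C, EtOAc, rt
Reagents that add atoms: none
Why: Catalytic hydrogenation of this hydrindenone is known to give the cis-fused dione, so H-10 is set syn to the C5 methyl by substrate control.

**Step 3**
Reactants: 5; 6 ethylene glycol
Product: 7 (3aR,7aS)-7a-methyl-cis-hexahydroindane-1,5-dione 5-(ethylene ketal)
Conditions: ethylene glycol (1.1 equiv), TsOH·H2O (cat.), benzene, reflux, Dean–Stark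
Reagents that add atoms: ethylene glycol, OCCO
Why: Acid-catalysed ketalisation should select the unhindered cyclohexanone carbonyl (C8) over the cyclopentanone flanked by the quaternary carbon, as in the 3- versus 17-ketone differentiation of steroids.

**Step 4**
Reactants: 7; 3
Product: 9 (3aR,7aS)-1-hydroxy-7a-methyl-1-[1-(phenylselanyl)ethyl]-cis-octahydroinden-5-one ethylene ketal (diastereomer mixture at the two new centres), via 1-(phenylselanyl)ethyllithium 8 (not isolated)
Conditions: 3, n-BuLi, THF, −78 °C; then 7, −78 → −40 °C; aq. NH4Cl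
Reagents that add atoms: 1,1-bis(phenylselanyl)ethane, CC([Se]c1ccccc1)[Se]c1ccccc1
Why: Se/Li exchange gives a weakly basic, strongly nucleophilic α-selenoalkyllithium that adds 1,2 to hindered enolisable ketones; the two new centres form as a mixture that is cleared in step 5.

**Step 5**
Reactants: 9
Product: 11 (4β,5β,10βH)-4,5-dimethyl-cis-decalin-3,8-dione 8-(ethylene ketal), via C4-epimeric ketone mixture 10 (not isolated)
Conditions: TlOEt (5 equiv), CHCl3, 20 °C; then NaOMe (cat.), MeOH, rt
Reagents that add atoms: none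
Why: Dichlorocarbene from CHCl3 and TlOEt adds to selenium and the resulting selenonium ylide turns PhSe into a leaving group; as the C4–Se bond ionises, the thallium alkoxide at C3 drives an anti-periplanar 1,2-shift of the C3–C5 bond to C4, forming the C3 ketone and the C4–C5 bond. The closest known reaction type is the ring enlargement of β-hydroxyalkyl selenides, a semipinacol rearrangement of the Tiffeneau–Demjanov family known for cyclobutanones and cyclopentanones. No ring is closed by cyclisation: the six-membered ring A arises from the five-membered ring by this 1,2-alkyl shift, with retention at the migrating C5. The only new stereocentre, C4, forms with inversion from a diastereomer mixture and is then equilibrated by methoxide to the equatorial 4β-methyl ketone, because the 4α epimer would place the methyl syn-axial to C9 in the cis-decalin. The step needs migration of the quaternary C5 in preference to the methylene C2 and to epoxide closure; the higher migratory aptitude of the more substituted carbon documented for this rearrangement, and the relief of eclipsing strain on going from cyclopentane to cyclohexane, should secure it. The ketal and the cis ring fusion are inert to these basic, non-oxidising conditions.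

**Step 6**
Reactants: 11
Product: 13 3α-hydroxy-4β,5β-dimethyl-10βH-cis-decalin-8-one, via 3α-hydroxy ketal 12 (not isolated)
Conditions: Li, NH3(l)/THF, EtOH, −78 → −33 °C; NH4Cl; then 2 M HCl, THF, rt
Reagents that add atoms: water, O
Why: Dissolving-metal reduction of a hindered cyclohexanone gives the thermodynamically favoured equatorial alcohol (3α, trans to the 4β-methyl), where hydride reagents would be unselective because the axial C5 methyl blocks axial attack; aqueous acid then hydrolyses the dioxolane.

**Step 7**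
Reactants: 13; 14 triethylsilyl trifluoromethanesulfonate; 15 mCPBA
Product: 17 3α,9β-bis(triethylsilyloxy)-4β,5β-dimethyl-10βH-cis-decalin-8-one, via bis-silyl enol ether 16 (not isolated)
Conditions: TESOTf (2.4 equiv), Et3N, CH2Cl2, 0 °C → rt; then mCPBA (1.1 equiv), NaHCO3, CH2Cl2, −20 → 0 °C
Reagents that add atoms: triethylsilyl trifluoromethanesulfonate, CC[Si](CC)(CC)OS(=O)(=O)C(F)(F)F; mCPBA, OOC(=O)c1cccc(Cl)c1
Why: Rubottom oxidation: the cis-fused decalone, like a 5β-3-keto steroid, should enolise towards the ring-fusion side (C9), and the peracid should attack the C8=C9 enol ether on the β face, opposite the axial C4, to give the equatorial 9β-silyloxy ketone after 1,4-silyl shift.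

**Step 8**
Reactants: 17; 18 acetone
Product: 20 3α,9β-dihydroxy-7β-(2-hydroxypropan-2-yl)-4β,5β-dimethyl-10βH-cis-decalin-8-one, via silylated aldol adduct 19 (not isolated)
Conditions: LDA, THF, −78 °C; acetone, −78 °C; aq. NH4Cl; then AcOH/THF/H2O (3:1:1), rt
Reagents that add atoms: acetone, CC(C)=O
Why: Kinetic deprotonation of the α-silyloxy ketone occurs at the C7 methylene, and the aldol addition should place the bulky hydroxypropyl group equatorial (7β), which is also the thermodynamic configuration at this epimerisable centre; mild acid then removes both silyl ethers.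

**Step 9**
Reactants: 20; 21 3-methylbut-2-enoyl chloride
Product: 22 3α,9β-bis(3-methylbut-2-enoyloxy)-11-hydroxy-10βH-eremophilan-8-one
Conditions: 3-methylbut-2-enoyl chloride (2.5 equiv), pyridine, DMAP (cat.), CH2Cl2, 0 °C → rt
Reagents that add atoms: 3-methylbut-2-enoyl chloride, CC(C)=CC(Cl)=O
Why: Acylation with the acid chloride esterifies the two equatorial secondary alcohols and leaves the hindered tertiary alcohol, while pyridine is too weak a base to deconjugate the senecioyl unit.

**Step 10**
Reactants: 22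
Product: 23 3α,9β-bis(3-methylbut-2-enoyloxy)-10βH-eremophil-11-en-8-one [(1R,3R,4aR,5R,6R,8aS)-4a,5-dimethyl-2-oxo-3-(prop-1-en-2-yl)decahydronaphthalene-1,6-diyl bis(3-methylbut-2-enoate)]
Conditions: SOCl2, pyridine, CH2Cl2, −20 → 0 °C
Reagents that add atoms: none
Why: E2 dehydration of the tertiary chlorosulfite should remove a methyl hydrogen in preference to the single hindered C7–H, the usual kinetic course for α-(2-hydroxyprop-2-yl) ketones, giving the isopropenyl group without touching the stereocentres.

**Compound list**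
1 | acetaldehyde | CC=O | starting material
2 | benzeneselenol | [SeH]c1ccccc1 | starting material
3 | 1,1-bis(phenylselanyl)ethane | CC([Se]c1ccccc1)[Se]c1ccccc1 | intermediate
4 | (S)-Hajos–Parrish ketone, (7aS)-7a-methyl-2,3,7,7a-tetrahydro-1H-indene-1,5(6H)-dione | C[C@]12CCC(=O)C=C1CCC2=O | starting material
5 | (3aR,7aS)-7a-methylhexahydro-1H-indene-1,5(4H)-dione (cis-fused) | C[C@]12CCC(=O)C[C@H]1CCC2=O | intermediate
6 | ethylene glycol | OCCO | starting material
7 | (3aR,7aS)-7a-methyl-cis-hexahydroindane-1,5-dione 5-(ethylene ketal) | C[C@]12CCC3(OCCO3)C[C@H]1CCC2=O | intermediate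
8 | 1-(phenylselanyl)ethyllithium | [Li]C(C)[Se]c1ccccc1 | intermediate
9 | (3aR,7aS)-1-hydroxy-7a-methyl-1-[1-(phenylselanyl)ethyl]-cis-octahydroinden-5-one ethylene ketal (diastereomer mixture at C1 and the side-chain carbon) | C[C@]12CCC3(OCCO3)C[C@H]1CCC2(O)C(C)[Se]c1ccccc1 | intermediate
10 | (5β,10βH)-4,5-dimethyl-cis-decalin-3,8-dione 8-(ethylene ketal), mixture of C4 epimers | C1C[C@@]2(C)[C@H](CCC(=O)C2C)CC13OCCO3 | intermediate
11 | (4β,5β,10βH)-4,5-dimethyl-cis-decalin-3,8-dione 8-(ethylene ketal) | C1C[C@@]2(C)[C@H](CCC(=O)[C@@H]2C)CC13OCCO3 | intermediate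
12 | 3α-hydroxy-4β,5β-dimethyl-10βH-cis-decalin-8-one ethylene ketal | C1C[C@@]2(C)[C@H](CC[C@@H](O)[C@@H]2C)CC13OCCO3 | intermediate
13 | 3α-hydroxy-4β,5β-dimethyl-10βH-cis-decalin-8-one | O=C1CC[C@@]2(C)[C@H](CC[C@@H](O)[C@@H]2C)C1 | intermediate
14 | triethylsilyl trifluoromethanesulfonate | CC[Si](CC)(CC)OS(=O)(=O)C(F)(F)F | starting material
15 | mCPBA (3-chloroperoxybenzoic acid) | OOC(=O)c1cccc(Cl)c1 | starting material
16 | 3α,8-bis(triethylsilyloxy)-4β,5β-dimethyl-10βH-cis-decal-8(9)-ene | C1C[C@@]2(C)[C@H](CC[C@@H](O[Si](CC)(CC)CC)[C@@H]2C)C=C1O[Si](CC)(CC)CC | intermediate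
17 | 3α,9β-bis(triethylsilyloxy)-4β,5β-dimethyl-10βH-cis-decalin-8-one | C1C[C@@]2(C)[C@H](CC[C@@H](O[Si](CC)(CC)CC)[C@@H]2C)[C@@H](O[Si](CC)(CC)CC)C1=O | intermediate
18 | acetone | CC(C)=O | starting material
19 | 7β-(2-hydroxypropan-2-yl)-3α,9β-bis(triethylsilyloxy)-4β,5β-dimethyl-10βH-cis-decalin-8-one | CC(C)(O)[C@H]1C[C@@]2(C)[C@H](CC[C@@H](O[Si](CC)(CC)CC)[C@@H]2C)[C@@H](O[Si](CC)(CC)CC)C1=O | intermediate
20 | 3α,9β-dihydroxy-7β-(2-hydroxypropan-2-yl)-4β,5β-dimethyl-10βH-cis-decalin-8-one | CC(C)(O)[C@H]1C[C@@]2(C)[C@H](CC[C@@H](O)[C@@H]2C)[C@@H](O)C1=O | intermediate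
21 | 3-methylbut-2-enoyl chloride (senecioyl chloride) | CC(C)=CC(Cl)=O | starting material
22 | 3α,9β-bis(3-methylbut-2-enoyloxy)-11-hydroxy-10βH-eremophilan-8-one | CC(C)(O)[C@H]1C[C@@]2(C)[C@H](CC[C@@H](OC(=O)C=C(C)C)[C@@H]2C)[C@@H](OC(=O)C=C(C)C)C1=O | intermediate
23 | 3α,9β-bis(3-methylbut-2-enoyloxy)-10βH-eremophil-11-en-8-one (CNP0264508.1) | C=C(C)[C@H]1C[C@@]2(C)[C@H](CC[C@@H](OC(=O)C=C(C)C)[C@@H]2C)[C@@H](OC(=O)C=C(C)C)C1=O | target

**Total step count:** 10. **Longest linear sequence:** 9 steps (4 → 23, steps 2–10); step 1 is a one-step side branch.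

**Steps most likely to fail**

1. Step 5. The 1,2-shift may take the methylene carbon C2 instead of the quaternary C5, or the alkoxide may close onto C4 to give a spiro-epoxide. The fallback sets out from 7 and comes back at 10. Wittig ethylidenation of 7 (EtPPh3Br, KOtBu, THF, reflux) would give the ethylidene ketal F1. OsO4/NMO dihydroxylation would give the tertiary/secondary diol F2, and mesylation of the secondary hydroxyl (MsCl, Et3N, CH2Cl2, −20 °C) the hydroxy mesylate F3. Et3Al (CH2Cl2, −78 °C) would then trigger the pinacol-type 1,2-shift from an aluminium alkoxide, which suppresses epoxide closure, giving ketone mixture 10; this is equilibrated to 11 as in step 5.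

2. Step 7. Enolisation of the C8 ketone may go towards C7 as well as C9, giving regioisomeric enol ethers and hence oxidation at the wrong carbon. The fallback sets out from 4 and comes back at 17; it takes the regiochemistry from the enone.
   - Conjugate reduction of 4 with Stryker's reagent in the presence of TESCl would give the cis-fused C8=C9 silyl enol ether F4 regiospecifically, and mCPBA the 9β-silyloxy dione F5.
   - Ketalisation of the six-ring ketone (TMSOCH2CH2OTMS, TMSOTf, −78 °C) would give the silyloxy ketal F6.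
   - Addition of 8 as in step 4 would give the selenide adduct F7, and TlOEt/CHCl3 then NaOMe as in step 5 the ring-expanded silyloxy ketone F8.
   - Li/NH3 would give the 3α-alcohol F9, and aqueous HCl would remove ketal and silyl ether to give the dihydroxy ketone F10.
   - Bis-silylation (TESOTf, 2,6-lutidine) would give 17.

3. Step 10. The elimination may remove the C7 proton instead of a methyl proton, giving the conjugated isopropylidene isomer. The fallback sets out from 17 and comes back at 23. Pd-catalysed α-alkenylation of the C7 enolate (LiHMDS; Pd2(dba)3, t-Bu3P, 2-bromopropene, THF) would install the isopropenyl group directly, giving the bis-silyl isopropenyl ketone F11. AcOH/THF/H2O would give the isopropenyl diol F12, and acylation with 21 as in step 9 would give 23.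

**Further compounds**
F1 | step 5 | (3aR,7aS)-1-ethylidene-7a-methyl-cis-octahydroinden-5-one ethylene ketal (mainly Z) | C[C@]12CCC3(OCCO3)C[C@H]1CCC2=CC
F2 | step 5 | (3aR,7aS)-1-hydroxy-1-(1-hydroxyethyl)-7a-methyl-cis-octahydroinden-5-one ethylene ketal | C[C@]12CCC3(OCCO3)C[C@H]1CCC2(O)C(C)O
F3 | step 5 | 1-[(3aR,7aS)-1-hydroxy-7a-methyl-5-oxo-cis-octahydroinden-1-yl]ethyl methanesulfonate ethylene ketal | C[C@]12CCC3(OCCO3)C[C@H]1CCC2(O)C(C)OS(C)(=O)=O
F4 | step 7 | (3aR,7aS)-7a-methyl-5-(triethylsilyloxy)-cis-2,3,3a,6,7,7a-hexahydroinden-1-one | C[C@]12CCC(O[Si](CC)(CC)CC)=C[C@H]1CCC2=O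
F5 | step 7 | (4β)-7a-methyl-4-(triethylsilyloxy)-cis-hexahydroindane-1,5-dione (O syn to the angular methyl) | C[C@]12CCC(=O)[C@H](O[Si](CC)(CC)CC)[C@H]1CCC2=O
F6 | step 7 | 5-(ethylene ketal) of F5 | C[C@]12CCC3(OCCO3)[C@H](O[Si](CC)(CC)CC)[C@H]1CCC2=O
F7 | step 7 | 1-hydroxy-1-[1-(phenylselanyl)ethyl] adduct of F6 | C[C@]12CCC3(OCCO3)[C@H](O[Si](CC)(CC)CC)[C@H]1CCC2(O)C(C)[Se]c1ccccc1
F8 | step 7 | 9β-(triethylsilyloxy)-4β,5β-dimethyl-10βH-cis-decalin-3,8-dione 8-(ethylene ketal) | C1C[C@@]2(C)[C@H](CCC(=O)[C@@H]2C)[C@@H](O[Si](CC)(CC)CC)C13OCCO3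
F9 | step 7 | 3α-hydroxy-9β-(triethylsilyloxy)-4β,5β-dimethyl-10βH-cis-decalin-8-one ethylene ketal | C1C[C@@]2(C)[C@H](CC[C@@H](O)[C@@H]2C)[C@@H](O[Si](CC)(CC)CC)C13OCCO3
F10 | step 7 | 3α,9β-dihydroxy-4β,5β-dimethyl-10βH-cis-decalin-8-one | C1C[C@@]2(C)[C@H](CC[C@@H](O)[C@@H]2C)[C@@H](O)C1=O
F11 | step 10 | 3α,9β-bis(triethylsilyloxy)-10βH-eremophil-11-en-8-one | C=C(C)[C@H]1C[C@@]2(C)[C@H](CC[C@@H](O[Si](CC)(CC)CC)[C@@H]2C)[C@@H](O[Si](CC)(CC)CC)C1=O
F12 | step 10 | 3α,9β-dihydroxy-10βH-eremophil-11-en-8-one | C=C(C)[C@H]1C[C@@]2(C)[C@H](CC[C@@H](O)[C@@H]2C)[C@@H](O)C1=O
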